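## The problem

Target **24** is a bisabolane-type sesquiterpenoid diester on a single cyclohexane ring. The ring is numbered here C1 (ketone), C2 (methyl-bearing epoxide carbon), C3 (epoxide CH), C4 (CH2), C5 and C6 (acetoxy carbon), and C5 carries the open chain C8(=C15H2)–C9H(O-angeloyl)–C10H2–C11H=C12(CH3)2. There are five stereocentres, all S: C2, C3, C5 and C6 on the ring, with the C5 branch and the epoxide oxygen on one face and the C6 acetate on the other, and C9 in the chain. C5 and C6 are vicinal and trans and are best set together. A C1 carbinol trans to the C6 oxygen can then deliver the epoxide oxygen to the face it occupies; this is needed because peroxide addition to a C2=C3 enone would be expected anti to the C5 branch. C9 is insulated from the ring by the sp2 carbon C8 and has to be set by a reagent. The fragile groups are the α-acetoxy ketone (acidic C6–H, acetyl migration), the epoxy ketone (base, nucleophiles), the angelate (Z to E isomerisation) and the allylic ester and two further alkenes of the chain (peracids, acid). The enabling feature is that C3 and C6 both bear oxygen and are 1,4-related across the ring, flanking the C1–C2(CH3) unit: they can be the two α-carbons of 3-methylfuran, with one bridging oxygen that stays on C6 and later leaves C3.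

## Retrosynthesis

**Epoxy ketone to enone.** The two epoxide C–O bonds and the C1 carbonyl are taken back together: **24** comes from epoxy alcohol **23** by oxidation, **23** from allylic alcohol **22** by hydroxyl-directed epoxidation, and **22** from acetoxy enone **21** by 1,2-reduction. Direct nucleophilic epoxidation of **21** is shorter but should place the oxygen trans to the C5 branch. The detour asks only that hydride enter C1 axially, which puts the carbinol trans to the C6 acetate and cis to the branch.

**Enone to oxygen bridge.** Re-forming the C3–O bond from the C6 oxygen turns **21** (through hydroxy enone **20**) into the 7-oxanorbornanone **19**. Forward, this is a strain-driven β-elimination that cannot go the other way, since the bridgehead C6 cannot enolise. The bridge hides the enone and the C6 hydroxyl in one inert ether; **19** comes from silyl ether **17** through alcohol **18**.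

**Angelate.** Cutting the C9–O ester bond gives alcohol **14** and angelic acid **15**. The ester is placed before the ring is unveiled because acylation then meets only ethers, and because the ester removes the C9 hydroxyl as a competing director in the epoxidation. The forward step must not isomerise the Z-alkene.

**C8–C9.** This cut divides **14** into the ring-bearing 2-iodoalkene **11** and 4-methylpent-3-enal **13**, the latter from commercial alcohol **12**. It removes the whole chain and the C9 stereocentre in one operation. The neighbouring cut C9–C10 would need an α-selective prenyl addition, and C5–C8 is already a bond of the cycloaddition. The forward coupling must be non-basic (**13** is a β,γ-unsaturated aldehyde) and controlled by the reagent.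

**C8 functionality.** Iodide **11** comes from terminal alkyne **9** by Markovnikov hydrometalation–iodination. Cutting C8≡C15 gives aldehyde **8**, which comes from bis-silyl ether **7** and diol **6**. Each precursor is simpler by one carbon or one protecting group.

**C1 oxygen.** The C1–O bond of **6** is taken back to the ring alkene of alcohol **4**. Hydroboration places boron on the unsubstituted carbon C1, away from the methyl-bearing C2. Alcohol **4** comes from imide **3** by reduction.

**Ring.** Cutting C3–C4 and C5–C6 of **3** gives 3-methylfuran **1** and acrylimide **2**, both commercial. No other cut creates the carbocycle, C5 and C6 at once. The forward reaction has to be regioselective (C3 to the acrylate β-carbon), endo and enantioselective.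

## Roads not taken

**Alternative 1:** Cut C5–C6 and C2=C3. tert-Butyl 3-oxopentanoate A1 adds to (E)-4-(tert-butyldiphenylsilyloxy)but-2-enal A2 under iminium catalysis, and acid then drives aldol condensation and decarboxylation to (R)-5-(silyloxymethyl)-2-methylcyclohex-2-enone A3.
- Merits: one catalytic pot from two acyclic partners, no regiochemical doubt, and the enone, the C2 methyl and C5 all in place. It reaches an enone in fewer operations than the chosen plan, which spends steps 3, 12 and 13 on the same task.
- Weak points: A3 has no C6 oxygen. It would have to be added through the kinetic α′-enolate, with the trans relationship resting on one remote substituent. The free enone would then face the hydride and organometallic steps of chain building or need masking. Once the C5 arm is an aldehyde, the C6 oxygen is β to it and α to the ketone, so elimination towards an aromatic ring is a standing threat.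
- Comparison: Alternative 1 is shorter to the carbocycle and surer in constitution. The chosen plan sets against it that C5 and C6 arise together, with their trans relationship fixed by the bicycle, and that the bridge protects both enone and C6 hydroxyl through steps 5–11.

**Alternative 2:** Cut C1–C2. The acyclic (Z)-iodoalkenyl α-acetoxy aldehyde A4 closes by intramolecular Ni/Cr-mediated addition to cyclohexenol A5, with the C1 hydroxyl trans to the C6 acetate.
- Merits: the closure gives the epoxide-directing carbinol directly, where the chosen route must reduce a ketone it has just made (step 14). The chain and C9 are assembled on an open chain, and the coupling tolerates the acetate.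
- Weak points: A4 carries C5, C6 and C9, each set in separate acyclic operations, so the prelude is long. A4 is an epimerisable α-acetoxy aldehyde. The new C1 centre depends on the facial bias of the cyclisation and is not redundant, because it steers the epoxide. A5 still needs its C9 silyl ether exchanged for the angelate.
- Comparison: the end-game is better by about two steps and there is no furan chemistry to worry about. The chosen plan answers with one catalytic step from two commercial compounds for ring, C5 and C6, and with a C1 carbinol whose configuration follows from axial hydride delivery to a biased enone.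

**Alternative 3:** Cut C4–C5 and C1–C6. (E)-1-(tert-Butyldimethylsilyloxy)-2-methylbuta-1,3-diene A6 and methyl (E)-4-oxopent-2-enoate A7 combine in a ketone-directed endo Diels–Alder to cyclohexene A8. The C6 acetyl is a latent acetate through Baeyer–Villiger oxidation.
- Merits: an all-carbon cycloaddition with no bridge to open. C2=C3 with its methyl and functionality at C1, C5 and C6 arrive in one step. The regiochemistry is hardly in doubt, and the acetyl-to-acetate change keeps configuration.
- Weak points: an enantioselective version needs a chiral Lewis acid that binds the ketone rather than the ester of A7 at one point, which is less secure than two-point chelation of **2**. The endo rule puts the C1 oxygen of A8 cis to the C6 substituent, the wrong face for directing the epoxide, so C1 would still pass through the ketone and be reduced again. The peracid of the Baeyer–Villiger step meets the trisubstituted C2=C3 alkene.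
- Comparison: the length is similar, and this road is better in regiochemical certainty and in needing no bridge opening. The chosen plan has the better-founded absolute control and never exposes an alkene to a peracid.

Key step: step 1

Assumption: the Cu(II)–tert-butyl-bis(oxazoline) catalyst is taken to discriminate the faces of **2** with 3-methylfuran as it does with furan, so the (R,R)-ligand is specified for the (1R,2R,4R) adduct; if the sense were opposite, the (S,S)-ligand would be used.

In the names below, exo means on the side of the oxygen bridge and endo the opposite side; locants are those of the target ring.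

## Route

Step 1
Reactants: 1 3-methylfuran; 2 3-acryloyl-1,3-oxazolidin-2-one
Product: 3 3-[(1R,2R,4R)-5-methyl-7-oxabicyclo[2.2.1]hept-5-ene-2-carbonyl]-1,3-oxazolidin-2-one (endo adduct; acyl group anti to the oxygen bridge)
Conditions: [Cu((R,R)-t-Bu-box)](SbF6)2 (5–10 mol%), excess 1, CH2Cl2, −78 °C; cold filtration through silica
Reagents that add atoms: none
Why: The imide binds the cationic Cu(II) complex through both carbonyl groups in the s-cis form, which lowers its LUMO and leaves one face of the alkene open. A concerted, asynchronous [4+2] cycloaddition follows; the closest known reaction type is the Cu(II)–bis(oxazoline)-catalysed endo Diels–Alder of furan itself with this acrylimide. The six-membered carbocycle is closed by intermolecular cycloaddition that forms C3–C4 and C5–C6 at once, the furan oxygen becoming the one-atom bridge of a 7-oxabicyclo[2.2.1]heptene. The C5 stereocentre is set by the catalyst, which selects the enantioface of the dienophile. The bridgeheads C3 and C6 are set relative to C5 by the endo transition state, which places the acyl group anti to the bridge and so gives the trans C5/C6 relationship of the target. The step needs regio-, endo- and enantioselectivity. The methyl group raises the HOMO coefficient at the adjacent furan α-carbon, which bonds to the electrophilic β-carbon as in the para rule for 2-substituted dienes. Operation at −78 °C keeps the kinetic endo adduct from reverting to the exo isomer.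

Step 2
Reactants: 3 endo imide adduct
Product: 4 [(1R,2S,4R)-5-methyl-7-oxabicyclo[2.2.1]hept-5-en-2-yl]methanol (endo-CH2OH)
Conditions: LiBH4, MeOH (1 equiv), THF, 0 °C
Reagents that add atoms: none
Why: Reductive cleavage of an N-acyloxazolidinone by LiBH4; hydride attacks the exocyclic carbonyl, no stereocentre is touched, and the cold conditions avoid cycloreversion of the still unsaturated bicycle.

Step 3
Reactants: 4 endo alcohol
Product: 6 7-oxanorbornane diol (exo-OH at C1; endo-CH3 at C2; endo-CH2OH at C5), via C1 alkylborane 5 (not isolated)
Conditions: BH3·THF (excess), THF, 0 °C to rt; then aq NaOH, 30% H2O2, 0 °C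
Reagents that add atoms: hydrogen peroxide OO
Why: Hydroboration–oxidation of a strained trisubstituted alkene: boron goes to the unsubstituted carbon C1 from the exo face, setting C1 and C2 by syn addition, and oxidation retains configuration; both centres are later erased (C1 becomes the ketone, C2 an alkene carbon), and a bridgehead β-oxygen cannot be eliminated from the borane.

Step 4
Reactants: 6 diol
Product: 7 bis(triethylsilyl) ether of 6 (TES on the C1 exo oxygen and on the primary oxygen)
Conditions: TESCl, imidazole, DMAP (cat.), CH2Cl2, 0 °C to rt
Reagents that add atoms: chlorotriethylsilane CC[Si](Cl)(CC)CC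
Why: Standard silylation of both hydroxyls; the two TES ethers differ enough (primary against hindered secondary) to be told apart in the next step.

Step 5
Reactants: 7 bis-TES ether
Product: 8 aldehyde (endo-CHO at C5; exo-OTES at C1; endo-CH3 at C2)
Conditions: (COCl)2, DMSO, CH2Cl2, −78 to −30 °C; then i-Pr2NEt, −78 to 0 °C
Reagents that add atoms: none
Why: Swern oxidation used as a selective oxidative desilylation: activated DMSO exchanges with the primary TES ether only and the alkoxysulfonium ion collapses to the aldehyde; the hindered base and low temperature keep the C5 centre, α to the new aldehyde, from enolising.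

Step 6
Reactants: 8 aldehyde
Product: 9 terminal alkyne (endo-ethynyl at C5; exo-OTES at C1; endo-CH3 at C2)
Conditions: dimethyl (1-diazo-2-oxopropyl)phosphonate, K2CO3, MeOH, 0 °C to rt
Reagents that add atoms: dimethyl (1-diazo-2-oxopropyl)phosphonate CC(=O)C(=[N+]=[N-])P(=O)(OC)OC
Why: Ohira–Bestmann variant of the Seyferth–Gilbert homologation: the diazophosphonate anion adds to the aldehyde, and loss of phosphate and nitrogen with 1,2-hydride shift gives the alkyne; addition is expected to outrun enolisation of the aldehyde.

Step 7
Reactants: 9 terminal alkyne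
Product: 11 2-iodoalkene (C5–C8(I)=C15H2; exo-OTES at C1; endo-CH3 at C2), via C8 alkenylalane 10 (not isolated)
Conditions: DIBAL-H, Ni(dppp)Cl2 (3 mol%), THF, 0 to 22 °C; then NIS, THF, 0 °C
Reagents that add atoms: N-iodosuccinimide O=C1CCC(=O)N1I
Why: Ni-catalysed α-selective (Markovnikov) hydroalumination of a terminal alkyl alkyne places aluminium on the internal carbon C8, and iodinolysis replaces it with retention; the conditions are neutral towards the bridging ether and the silyl ether.

Step 8
Reactants: 12 4-methylpent-3-en-1-ol
Product: 13 4-methylpent-3-enal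
Conditions: Dess–Martin periodinane, NaHCO3, CH2Cl2, 0 °C; used at once as a cold solution
Reagents that add atoms: none
Why: Dess–Martin oxidation under buffered, non-basic conditions, so the β,γ-alkene is not drawn into conjugation.

Step 9
Reactants: 11 2-iodoalkene; 13 4-methylpent-3-enal
Product: 14 (9S)-allylic alcohol (C5–C8(=CH2)–C9H(OH)–CH2CH=C(CH3)2; exo-OTES at C1)
Conditions: CrCl2, chiral oxazoline–sulfonamide ligand, Et3N, NiCl2 (cat.), THF, rt; 13 added to the preformed Cr–ligand complex
Reagents that add atoms: none
Why: Asymmetric Nozaki–Hiyama–Kishi coupling: Ni(0) inserts into the C–I bond, the alkenyl group passes to Cr(III) and adds to the aldehyde only; the ligand on chromium selects the aldehyde face (the antipode that gives 9S is used), and no free base meets the isomerisable aldehyde.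

Step 10
Reactants: 14 (9S)-allylic alcohol; 15 angelic acid ((Z)-2-methylbut-2-enoic acid)
Product: 17 C9 angelate (exo-OTES at C1), via mixed anhydride 16 (not isolated)
Conditions: 15, 2,4,6-trichlorobenzoyl chloride, Et3N, PhMe, rt; then 14, PhMe, 75 °C
Reagents that add atoms: none
Why: Yamaguchi-type esterification through the mixed anhydride, run without a nucleophilic pyridine catalyst so that the Z-alkene is not isomerised by conjugate addition–elimination; C9 is acylated with retention, and the saturated bicycle tolerates the heating.

Step 11
Reactants: 17 C9 angelate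
Product: 18 C1 exo-alcohol (7-oxanorbornane with the complete C5 side chain)
Conditions: HF·pyridine, pyridine, THF, 0 °C to rt
Reagents that add atoms: none
Why: Buffered fluoride cleavage of a secondary TES ether; esters, alkenes and the bridging ether are unaffected.

Step 12
Reactants: 18 C1 exo-alcohol
Product: 19 7-oxanorbornan-2-one (C1 ketone; oxygen bridge C3–O–C6; endo-CH3 at C2)
Conditions: Dess–Martin periodinane, NaHCO3, CH2Cl2, 0 °C to rt
Reagents that add atoms: none
Why: Dess–Martin oxidation of a secondary alcohol under buffered conditions that do not enolise the strained β-alkoxy ketone.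

Step 13
Reactants: 19 7-oxanorbornan-2-one
Product: 21 (5S,6S)-6-acetoxy-2-methylcyclohex-2-enone bearing the C5 side chain, via hydroxy enone 20 (not isolated)
Conditions: DBU (cat.), CH2Cl2, −20 to 0 °C; then Ac2O, pyridine, DMAP (cat.), 0 °C
Reagents that add atoms: acetic anhydride CC(=O)OC(C)=O
Why: E1cB β-elimination of a 7-oxanorbornan-2-one: the ketone can enolise only towards C2 (C6 is a bridgehead), the enolate expels the bridge oxygen from C3 with release of strain, and the freed C6 hydroxyl, unchanged in configuration and trans to the C5 branch, is acetylated in the same flask before the α-ketol can equilibrate.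

Step 14
Reactants: 21 acetoxy enone
Product: 22 allylic alcohol (C1–OH trans to C6–OAc and cis to the C5 branch)
Conditions: NaBH4, CeCl3·7H2O, MeOH, −78 °C
Reagents that add atoms: none
Why: Luche 1,2-reduction: in the half-chair with the C5 and C6 substituents equatorial the small hydride enters C1 axially, anti to the axial C6–H, and gives the equatorial carbinol; the low temperature disfavours acetyl migration.

Step 15
Reactants: 22 allylic alcohol
Product: 23 epoxy alcohol (C2–C3 epoxide cis to C1–OH and to the C5 branch)
Conditions: VO(acac)2 (cat.), t-BuOOH, CH2Cl2, 0 °C to rt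
Reagents that add atoms: tert-butyl hydroperoxide CC(C)(C)OO
Why: Vanadium-catalysed hydroxyl-directed epoxidation: the peroxide is delivered from the vanadate ester of the C1 alcohol to the same face of C2=C3, setting C2 and C3; the electron-rich prenyl alkene, the esterified allylic alkene and the angelate are not engaged.

Step 16
Reactants: 23 epoxy alcohol
Product: 24 CNP0150645.2 (target)
Conditions: Dess–Martin periodinane, NaHCO3, CH2Cl2, 0 °C
Reagents that add atoms: none
Why: Dess–Martin oxidation of the C1 carbinol to the ketone under neutral conditions, which leave the epoxide, the acidic C6–H and the Z-ester untouched.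

## Compound list

1 | 3-methylfuran | Cc1ccoc1 | starting material
2 | 3-acryloyl-1,3-oxazolidin-2-one | C=CC(=O)N1CCOC1=O | starting material
3 | 3-[(1R,2R,4R)-5-methyl-7-oxabicyclo[2.2.1]hept-5-ene-2-carbonyl]-1,3-oxazolidin-2-one (endo) | O=C([C@@H]1C[C@@H]2C(C)=C[C@H]1O2)N1CCOC1=O | intermediate
4 | [(1R,2S,4R)-5-methyl-7-oxabicyclo[2.2.1]hept-5-en-2-yl]methanol (endo) | OC[C@@H]1C[C@@H]2C(C)=C[C@H]1O2 | intermediate
5 | C1-exo alkylborane from 4 (drawn in its simplest form, RBH2 with the primary oxygen as O–BH2) | BOC[C@@H]1C[C@@H]2[C@H](C)[C@@H](B)[C@H]1O2 | intermediate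
6 | 7-oxanorbornane diol: exo-OH at C1, endo-CH3 at C2, endo-CH2OH at C5, oxygen bridge C3–O–C6 | OC[C@@H]1C[C@@H]2[C@H](C)[C@@H](O)[C@H]1O2 | intermediate
7 | bis(triethylsilyl) ether of 6 | CC[Si](CC)(CC)OC[C@@H]1C[C@@H]2[C@H](C)[C@@H](O[Si](CC)(CC)CC)[C@H]1O2 | intermediate
8 | aldehyde: endo-CHO at C5, exo-OTES at C1, endo-CH3 at C2 | O=C[C@@H]1C[C@@H]2[C@H](C)[C@@H](O[Si](CC)(CC)CC)[C@H]1O2 | intermediate
9 | alkyne: endo-ethynyl at C5, exo-OTES at C1, endo-CH3 at C2 | C#C[C@@H]1C[C@@H]2[C@H](C)[C@@H](O[Si](CC)(CC)CC)[C@H]1O2 | intermediate
10 | C8 alkenyl(diisobutyl)alane from 9 | C=C([Al](CC(C)C)CC(C)C)[C@@H]1C[C@@H]2[C@H](C)[C@@H](O[Si](CC)(CC)CC)[C@H]1O2 | intermediate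
11 | 2-iodoalkene: endo-(1-iodovinyl) at C5, exo-OTES at C1, endo-CH3 at C2 | C=C(I)[C@@H]1C[C@@H]2[C@H](C)[C@@H](O[Si](CC)(CC)CC)[C@H]1O2 | intermediate
12 | 4-methylpent-3-en-1-ol | CC(C)=CCCO | starting material
13 | 4-methylpent-3-enal | CC(C)=CCC=O | intermediate
14 | (9S)-allylic alcohol: C5–C(=CH2)–CH(OH)–CH2CH=C(CH3)2 on the oxanorbornane, exo-OTES at C1 | C=C([C@H](CC=C(C)C)O)[C@@H]1C[C@@H]2[C@H](C)[C@@H](O[Si](CC)(CC)CC)[C@H]1O2 | intermediate
15 | angelic acid, (Z)-2-methylbut-2-enoic acid | C/C=C(/C)C(=O)O | starting material
16 | (Z)-2-methylbut-2-enoic 2,4,6-trichlorobenzoic anhydride | C/C=C(/C)C(=O)OC(=O)c1c(Cl)cc(Cl)cc1Cl | intermediate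
17 | (9S)-angelate of 14, exo-OTES at C1 | C=C([C@H](CC=C(C)C)OC(=O)/C(C)=C\C)[C@@H]1C[C@@H]2[C@H](C)[C@@H](O[Si](CC)(CC)CC)[C@H]1O2 | intermediate
18 | C1 exo-alcohol with the complete side chain | C=C([C@H](CC=C(C)C)OC(=O)/C(C)=C\C)[C@@H]1C[C@@H]2[C@H](C)[C@@H](O)[C@H]1O2 | intermediate
19 | 7-oxanorbornan-2-one: C1 ketone, oxygen bridge C3–O–C6, endo-CH3 at C2 | C=C([C@H](CC=C(C)C)OC(=O)/C(C)=C\C)[C@@H]1C[C@@H]2[C@H](C)C(=O)[C@H]1O2 | intermediate
20 | (5S,6S)-6-hydroxy-2-methylcyclohex-2-enone with the C5 side chain (OH trans to the branch) | C=C([C@H](CC=C(C)C)OC(=O)/C(C)=C\C)[C@@H]1CC=C(C)C(=O)[C@H]1O | intermediate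
21 | (5S,6S)-6-acetoxy-2-methylcyclohex-2-enone with the C5 side chain | C=C([C@H](CC=C(C)C)OC(=O)/C(C)=C\C)[C@@H]1CC=C(C)C(=O)[C@H]1OC(C)=O | intermediate
22 | cyclohex-2-enol: C1–OH trans to C6–OAc, cis to the C5 branch | C=C([C@H](CC=C(C)C)OC(=O)/C(C)=C\C)[C@@H]1CC=C(C)[C@H](O)[C@H]1OC(C)=O | intermediate
23 | epoxy alcohol: C2–C3 epoxide cis to C1–OH and to the C5 branch, C6–OAc trans | C=C([C@H](CC=C(C)C)OC(=O)/C(C)=C\C)[C@@H]1C[C@@H]2O[C@]2(C)[C@H](O)[C@H]1OC(C)=O | intermediate
24 | CNP0150645.2: (2S,3S,5S,6S)-6-acetoxy-2,3-epoxy-2-methylcyclohexanone with the (9S)-angeloyloxy side chain at C5 | C=C([C@H](CC=C(C)C)OC(=O)/C(C)=C\C)[C@@H]1C[C@@H]2O[C@]2(C)C(=O)[C@H]1OC(C)=O | target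

## Step count and least certain steps

Total: 16 steps. Longest linear sequence: 15 steps (steps 1–7 and 9–16); step 8 is a one-step branch.

**Step 1 (key step).** The electron-rich furan may add in conjugate (Friedel–Crafts) fashion instead of cyclising. Bonding may be shared between the two furan α-carbons. The adduct may also revert and return as the exo or less enantioenriched isomer if it warms with the Lewis acid present.
Fallback, from 1 back to 4: facial control is moved to a covalently bound auxiliary. (S)-4-Benzyloxazolidin-2-one is N-acryloylated to (S)-3-acryloyl-4-benzyl-1,3-oxazolidin-2-one F1. F1 is combined with 1 under an achiral chelating Lewis acid (Et2AlCl or MgBr2·OEt2, CH2Cl2, −78 °C). The benzyl group shields one face of the chelated s-cis dienophile, and the diastereomers can be separated, giving the auxiliary-bearing endo adduct F2. LiBH4 reduction of F2 gives 4.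

**Step 6.** Base-induced enolisation of the aldehyde would epimerise C5 or expel the bridge oxygen from C6, opening the bicycle in the wrong direction.
Fallback, from 8 back to 9: a two-stage homologation whose carbonyl-addition stage is not basic. CBr4/PPh3 (CH2Cl2, 0 °C) converts 8 into the 1,1-dibromoalkene F3. n-BuLi (THF, −78 °C) then gives 9 by elimination, exchange and protonation.

**Step 9.** The ligand may not control the aldehyde face against the bias of the neighbouring C5 centre, and the aldehyde may isomerise into conjugation before it couples.
Fallback, from 11 and 13 back to 14: C–C bond formation and stereocontrol are separated. The unselective Ni/Cr coupling (CrCl2, NiCl2 cat., DMSO) gives the C9-epimeric alcohol mixture F4. Dess–Martin oxidation gives the C9 ketone F5. Corey–Bakshi–Shibata reduction with the (R)-methyl-oxazaborolidine and catecholborane (PhMe, −78 °C) then treats the branched alkenyl group as the large substituent and gives 14.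

**Step 10.** Z to E isomerisation of the activated acid to the tiglate, or slow acylation of the hindered allylic alcohol.
Fallback, from 14 back to 17: the Z-alkene is built after the ester bond. 14 is esterified (DCC, DMAP) with 2-[bis(2,2,2-trifluoroethoxy)phosphoryl]propanoic acid to the phosphonopropionate F6. Still–Gennari olefination of F6 with acetaldehyde (KHMDS, 18-crown-6, THF, −78 °C) forms the Z-trisubstituted ester 17.

**Step 14.** Acetyl migration from the C6 oxygen to the new C1 alkoxide, or hydride delivery to the wrong face; either would misdirect the epoxidation.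
Fallback, from 19 back to 24: the C6 oxygen is carried as a silyl ether and acetylated last.
- TESOTf/Et3N opens 19 directly to the 6-triethylsilyloxy enone F7.
- Luche reduction gives the allylic alcohol F8.
- VO(acac)2/t-BuOOH gives the epoxy alcohol F9.
- Dess–Martin oxidation gives the silyloxy epoxy ketone F10.
- HF·pyridine gives the hydroxy epoxy ketone F11.
- Ac2O/pyridine gives 24.

## Further compounds

F1 | step 1 | (S)-3-acryloyl-4-benzyl-1,3-oxazolidin-2-one | C=CC(=O)N1[C@@H](Cc2ccccc2)COC1=O
F2 | step 1 | (4S)-4-benzyl-3-[(1R,2R,4R)-5-methyl-7-oxabicyclo[2.2.1]hept-5-ene-2-carbonyl]-1,3-oxazolidin-2-one | O=C([C@@H]1C[C@@H]2C(C)=C[C@H]1O2)N1[C@@H](Cc2ccccc2)COC1=O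
F3 | step 6 | 1,1-dibromoalkene: endo-(2,2-dibromovinyl) at C5, exo-OTES at C1, endo-CH3 at C2 | BrC(Br)=C[C@@H]1C[C@@H]2[C@H](C)[C@@H](O[Si](CC)(CC)CC)[C@H]1O2
F4 | step 9 | C9-epimeric mixture of allylic alcohol 14 and its 9R isomer | C=C(C(O)CC=C(C)C)[C@@H]1C[C@@H]2[C@H](C)[C@@H](O[Si](CC)(CC)CC)[C@H]1O2
F5 | step 9 | C9 ketone (α-methylene ketone) from F4 | C=C(C(=O)CC=C(C)C)[C@@H]1C[C@@H]2[C@H](C)[C@@H](O[Si](CC)(CC)CC)[C@H]1O2
F6 | step 10 | 2-[bis(2,2,2-trifluoroethoxy)phosphoryl]propanoate of 14 | C=C([C@H](CC=C(C)C)OC(=O)C(C)P(=O)(OCC(F)(F)F)OCC(F)(F)F)[C@@H]1C[C@@H]2[C@H](C)[C@@H](O[Si](CC)(CC)CC)[C@H]1O2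
F7 | step 14 | (5S,6S)-2-methyl-6-(triethylsilyloxy)cyclohex-2-enone with the C5 side chain | C=C([C@H](CC=C(C)C)OC(=O)/C(C)=C\C)[C@@H]1CC=C(C)C(=O)[C@H]1O[Si](CC)(CC)CC
F8 | step 14 | cyclohex-2-enol: C1–OH trans to C6–OTES | C=C([C@H](CC=C(C)C)OC(=O)/C(C)=C\C)[C@@H]1CC=C(C)[C@H](O)[C@H]1O[Si](CC)(CC)CC
F9 | step 14 | epoxy alcohol: epoxide cis to C1–OH, C6–OTES trans | C=C([C@H](CC=C(C)C)OC(=O)/C(C)=C\C)[C@@H]1C[C@@H]2O[C@]2(C)[C@H](O)[C@H]1O[Si](CC)(CC)CC
F10 | step 14 | 6-triethylsilyloxy epoxy ketone | C=C([C@H](CC=C(C)C)OC(=O)/C(C)=C\C)[C@@H]1C[C@@H]2O[C@]2(C)C(=O)[C@H]1O[Si](CC)(CC)CC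
F11 | step 14 | 6-hydroxy epoxy ketone (deacetyl target) | C=C([C@H](CC=C(C)C)OC(=O)/C(C)=C\C)[C@@H]1C[C@@H]2O[C@]2(C)C(=O)[C@H]1O
A1 | alternative 1 | tert-butyl 3-oxopentanoate | CCC(=O)CC(=O)OC(C)(C)C
A2 | alternative 1 | (E)-4-(tert-butyldiphenylsilyloxy)but-2-enal | O=C/C=C/CO[Si](c1ccccc1)(c1ccccc1)C(C)(C)C
A3 | alternative 1 | (R)-5-[(tert-butyldiphenylsilyloxy)methyl]-2-methylcyclohex-2-en-1-one | C(O[Si](c1ccccc1)(c1ccccc1)C(C)(C)C)[C@@H]1CC=C(C)C(=O)C1
A4 | alternative 2 | acyclic (Z)-iodoalkenyl α-acetoxy aldehyde (C1 aldehyde, C2 iodide, C9 OTBS) | C=C([C@H](CC=C(C)C)O[Si](C)(C)C(C)(C)C)[C@H](C/C=C(\I)C)[C@H](OC(C)=O)C=O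
A5 | alternative 2 | cyclohexenol with C1–OH trans to C6–OAc and C9 OTBS | C=C([C@H](CC=C(C)C)O[Si](C)(C)C(C)(C)C)[C@@H]1CC=C(C)[C@H](O)[C@H]1OC(C)=O
A6 | alternative 3 | (E)-1-(tert-butyldimethylsilyloxy)-2-methylbuta-1,3-diene | C=C/C(C)=C/O[Si](C)(C)C(C)(C)C
A7 | alternative 3 | methyl (E)-4-oxopent-2-enoate | COC(=O)/C=C/C(C)=O
A8 | alternative 3 | cyclohexene adduct: C1–OTBS cis to C6 acetyl, C5 ester trans | COC(=O)[C@@H]1CC=C(C)[C@@H](O[Si](C)(C)C(C)(C)C)[C@H]1C(C)=O
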